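**Strategy.** Locants: C1 carbonyl carbon, C2 quaternary epoxide carbon carrying the farnesyl chain, C3 epoxide methine, C4 carbinol carbon, C5 alkene carbon carrying C7H2O, C6 alkene CH. The epoxide oxygen spanning C2–C3 and the C4 hydroxyl are cis on the six-membered ring. Both are traced to one O2 delivered across C2 and C5 of a C2=C3–C4=C5 cyclohexadiene. That single photooxygenation makes both C–O bonds, closes the 2,3-dioxabicyclo[2.2.2]octene ring and fixes C2/C5 from a CBS-derived C1 silyl ether. The diene already bears the allyl-protected hydroxymethylglutarate on C7, so only rearrangement, unmasking and C1 oxidation remain.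

Key step: step 12

Remarks: farnesyl = (2E,6E)-3,7,11-trimethyldodeca-2,6,10-trien-1-yl; TBS = tert-butyldimethylsilyl. C1–C7 in the Why lines are the target locants above; systematic names keep their own numbering.
Assumption: the mono-ethylene ketal 1 of cyclohexane-1,3-dione is bought as such, because direct mono-ketalisation of the dione is unreliable.

**Ring fragment**

Step 1
Reactants: 1 1,4-dioxaspiro[4.5]decan-7-one
Product: 3 1,4-dioxaspiro[4.5]dec-8-en-7-one, via trimethylsilyl enol ether 2 (not isolated)
Conditions: LiN(iPr)2, Me3SiCl, THF, −78 °C; then Pd(OAc)2 (10 mol %), O2 (1 atm), DMSO, rt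
Reagents that add atoms: none
Why: Saegusa–Ito dehydrogenation, in which kinetic deprotonation should occur at C8 away from the fully substituted ketal carbon and divalent palladium oxidises the silyl enol ether by β-hydride loss, while the ketal keeps the ring from tautomerising to a phenol.

Step 2
Reactants: 3 1,4-dioxaspiro[4.5]dec-8-en-7-one
Product: 4 8-iodo-1,4-dioxaspiro[4.5]dec-8-en-7-one
Conditions: I2, pyridine, CH2Cl2, 0 °C to rt
Reagents that add atoms: iodine, II
Why: α-Iodination of an enone by conjugate addition of pyridine, iodination of the enolate and elimination (a Baylis–Hillman-type sequence), under conditions too weakly basic to open the β-ketal.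

Step 3
Reactants: 4 8-iodo-1,4-dioxaspiro[4.5]dec-8-en-7-one
Product: 5 (7R)-8-iodo-1,4-dioxaspiro[4.5]dec-8-en-7-ol
Conditions: (S)-2-methyl-CBS-oxazaborolidine (20 mol %), BH3·SMe2, THF, −20 °C; MeOH quench
Reagents that add atoms: none
Why: Corey–Bakshi–Shibata reduction, in which the iodovinyl arm should act as the large group as in other 2-haloenones, so the (S)-catalyst should deliver hydride to give the (R)-carbinol, the future C1.

Step 4
Reactants: 5 (7R)-8-iodo-1,4-dioxaspiro[4.5]dec-8-en-7-ol
Product: 6 tert-butyl{[(7R)-8-iodo-1,4-dioxaspiro[4.5]dec-8-en-7-yl]oxy}dimethylsilane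
Conditions: tBuMe2SiCl, imidazole, DMF, rt
Reagents that add atoms: tert-butyldimethylsilyl chloride, CC(C)(C)[Si](C)(C)Cl
Why: Imidazole-promoted silylation of a secondary allylic alcohol installs the bulky group that will later shield one diene face, without touching the stereocentre.

Step 5
Reactants: 6 tert-butyl{[(7R)-8-iodo-1,4-dioxaspiro[4.5]dec-8-en-7-yl]oxy}dimethylsilane; 7 (2E,6E)-farnesyl bromide
Product: 10 tert-butyl{[(7R)-8-farnesyl-1,4-dioxaspiro[4.5]dec-8-en-7-yl]oxy}dimethylsilane, via alkenyllithium 8 (not isolated), via alkenylzinc chloride 9 (not isolated)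
Conditions: t-BuLi (2 equiv), Et2O, −78 °C; ZnCl2, THF, −78 to 0 °C; then 7, Pd(PPh3)4 (5 mol %), THF, 0 °C to rt
Reagents that add atoms: none
Why: Negishi alkenyl–allyl coupling, in which the alkenylzinc from iodine–lithium exchange and transmetalation should couple with the π-allyl complex of 7 and zerovalent palladium at the unsubstituted allyl terminus, with the 2E geometry retained, to form the C2–C1′ bond.

Step 6
Reactants: 10 tert-butyl{[(7R)-8-farnesyl-1,4-dioxaspiro[4.5]dec-8-en-7-yl]oxy}dimethylsilane
Product: 11 (5R)-5-[(tert-butyldimethylsilyl)oxy]-4-farnesylcyclohex-3-en-1-one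
Conditions: pyridinium p-toluenesulfonate (20 mol %), acetone/H2O, 40 °C
Reagents that add atoms: water, O
Why: Mild acid-catalysed acetal hydrolysis should free the C5 ketone while the secondary TBS ether, the chain alkenes and the unconjugated position of the ring double bond are preserved.

Step 7
Reactants: 11 (5R)-5-[(tert-butyldimethylsilyl)oxy]-4-farnesylcyclohex-3-en-1-one
Product: 13 (5R)-5-[(tert-butyldimethylsilyl)oxy]-4-farnesylcyclohexa-1,3-dien-1-yl trifluoromethanesulfonate, via potassium dienolate 12 (not isolated)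
Conditions: KN(SiMe3)2, THF, −78 °C; then 2-[N,N-bis(trifluoromethylsulfonyl)amino]-5-chloropyridine, −78 °C
Reagents that add atoms: 2-[N,N-bis(trifluoromethylsulfonyl)amino]-5-chloropyridine, O=S(=O)(N(c1ccc(Cl)cn1)S(=O)(=O)C(F)(F)F)C(F)(F)F
Why: Kinetic deprotonation at C4, which is both α to the ketone and allylic, should give the extended dienolate, and O-sulfonylation at −78 °C with the fast pyridyl triflimide gives the linear dienyl triflate (enol triflate formation) before silyloxide can be expelled.

Step 8
Reactants: 13 (5R)-5-[(tert-butyldimethylsilyl)oxy]-4-farnesylcyclohexa-1,3-dien-1-yl trifluoromethanesulfonate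
Product: 14 {(5R)-5-[(tert-butyldimethylsilyl)oxy]-4-farnesylcyclohexa-1,3-dien-1-yl}methanol
Conditions: Bu3SnCH2OH, Pd(PPh3)4 (10 mol %), LiCl, 1,4-dioxane, 90 °C
Reagents that add atoms: (tributylstannyl)methanol, OC[Sn](CCCC)(CCCC)CCCC
Why: Stille coupling of an alkenyl triflate with the hydroxymethylstannane (chloride-assisted transmetalation) attaches C7 to C5 as the free alcohol in one operation.

**Side-chain acid**

Step 9
Reactants: 15 (R)-mevalonolactone
Product: 17 prop-2-en-1-yl (3R)-3,5-dihydroxy-3-methylpentanoate, via potassium (R)-mevalonate 16 (not isolated)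
Conditions: KOH (1 equiv), H2O, rt; evaporate; then allyl bromide, DMF, 0 °C to rt
Reagents that add atoms: potassium hydroxide, [K+].[OH-]; allyl bromide, C=CCBr
Why: Saponification of the lactone followed by SN2 O-alkylation of the carboxylate under neutral conditions protects the original carboxyl without touching the tertiary stereocentre; the hydroxy ester is used at once to avoid relactonisation.

Step 10
Reactants: 17 prop-2-en-1-yl (3R)-3,5-dihydroxy-3-methylpentanoate
Product: 19 (3R)-3-hydroxy-3-methyl-5-oxo-5-(prop-2-en-1-yloxy)pentanoic acid, via aldehyde 18 (not isolated)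
Conditions: TEMPO (20 mol %), PhI(OAc)2, MeCN/H2O, rt
Reagents that add atoms: water, O
Why: Oxoammonium-mediated oxidation takes the primary alcohol through the aldehyde hydrate to the acid and leaves the tertiary alcohol alone; esterifying this newly oxidised arm with the ring alcohol is what turns the (R)-lactone into the side-chain configuration of the target.

**Union and end-game**

Step 11
Reactants: 14 {(5R)-5-[(tert-butyldimethylsilyl)oxy]-4-farnesylcyclohexa-1,3-dien-1-yl}methanol; 19 (3R)-3-hydroxy-3-methyl-5-oxo-5-(prop-2-en-1-yloxy)pentanoic acid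
Product: 20 {(5R)-5-[(tert-butyldimethylsilyl)oxy]-4-farnesylcyclohexa-1,3-dien-1-yl}methyl prop-2-en-1-yl (3S)-3-hydroxy-3-methylpentanedioate
Conditions: iPrN=C=NiPr, 4-(dimethylamino)pyridine (20 mol %), CH2Cl2, 0 °C
Reagents that add atoms: none
Why: Steglich esterification acylates the only reactive hydroxyl (primary, allylic) under near-neutral conditions that the acid-sensitive silyloxy diene tolerates, while the tertiary alcohol of 19 is too hindered to compete.

Step 12
Reactants: 20 {(5R)-5-[(tert-butyldimethylsilyl)oxy]-4-farnesylcyclohexa-1,3-dien-1-yl}methyl prop-2-en-1-yl (3S)-3-hydroxy-3-methylpentanedioate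
Product: 21 endoperoxide of 20 (2,3-dioxabicyclo[2.2.2]oct-5-ene with the O–O bridge joining C2 and C5 anti to the C1 silyloxy group)
Conditions: O2, 5,10,15,20-tetraphenylporphyrin (1 mol %), white LED, CH2Cl2, −78 °C; stopped when 20 is consumed
Reagents that add atoms: oxygen, O=O
Why: The photoexcited porphyrin passes its triplet energy to O2, and the resulting singlet oxygen adds as the two-atom partner across C2 and C5 of the s-cis ring diene in a concerted, suprafacial [4+2] cycloaddition that forms the C2–O and C5–O bonds together. The closest known case is the photooxygenation of α-terpinene to ascaridole, likewise a 1,4-disubstituted cyclohexa-1,3-diene. The six-membered 1,2-dioxane ring, and with it the 2,3-dioxabicyclo[2.2.2]oct-5-ene, is closed by the cycloaddition itself, both ring bonds arising on the same diene face. C2 and C5 are created together and are controlled by C1: allylic strain with the C2 side chain should hold the bulky silyloxy group pseudoaxial, so oxygen should approach from the opposite face. The step needs chemoselectivity for the ring diene over the three trisubstituted chain alkenes; a cisoid, electron-rich diene should cycloadd much faster than isolated alkenes undergo the ene reaction, and low temperature with a stop at full diene conversion protects the chain, while the terminal allyl ester alkene is inert.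

Step 13
Reactants: 21 endoperoxide of 20
Product: 22 syn-bis-epoxide (C2–C3 and C4–C5 oxiranes on one face and anti to the C1 silyloxy group; C7 ester unchanged)
Conditions: Co(TPP) (cobalt 5,10,15,20-tetraphenylporphyrinate, 5 mol %), CH2Cl2, −20 to 0 °C
Reagents that add atoms: none
Why: Divalent cobalt cleaves the weak O–O bond by one-electron transfer and each oxygen closes 3-exo onto its neighbouring alkene carbon (the known endoperoxide to syn-bis-epoxide rearrangement, as in ascaridole to isoascaridole), so C3 and C4 are set on the face the bridge occupied, and the fully substituted bridgeheads exclude the hydrogen-shift route to hydroxy enones.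

Step 14
Reactants: 22 syn-bis-epoxide
Product: 24 syn-bis-epoxide with free C1 hydroxyl and free side-chain carboxylic acid, via silyl-protected carboxylic acid 23 (not isolated)
Conditions: Pd(PPh3)4 (5 mol %), morpholine, THF, rt; then Bu4NF, THF, 0 °C to rt; pH 4 buffer work-up
Reagents that add atoms: none
Why: Tsuji–Trost deallylation (π-allyl complex of zerovalent palladium trapped by morpholine) is safe here because the molecule holds no other allylic leaving group, and fluoride then cleaves the TBS ether, with the morpholinium carboxylate buffering the alkoxide so that oxirane migration is not expected.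

Step 15
Reactants: 24 syn-bis-epoxide with free C1 hydroxyl and free side-chain carboxylic acid
Product: 26 CNP0134663.2 (target), via bis-epoxy ketone 25 (not isolated)
Conditions: Dess–Martin periodinane, CH2Cl2, 0 °C; aq. Na2S2O3 quench and extraction at pH 4; then Et3N, CH2Cl2, 0 °C; pH 4 work-up
Reagents that add atoms: none
Why: Dess–Martin oxidation converts the only oxidisable alcohol (C1; the side-chain hydroxyl is tertiary) into the ketone, and triethylamine then enolises toward C6 so that the enolate expels the C5–O bond of the adjacent oxirane (E1cB-type opening of a β,γ-epoxy ketone), which gives the C5=C6 enone and leaves the C4 hydroxyl cis to the C2–C3 oxirane.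

**Compound list**

1 | 1,4-dioxaspiro[4.5]decan-7-one | O=C1CCCC2(C1)OCCO2 | starting material
2 | (1,4-dioxaspiro[4.5]dec-7-en-7-yloxy)trimethylsilane | C[Si](C)(C)OC1=CCCC2(C1)OCCO2 | intermediate (not isolated)
3 | 1,4-dioxaspiro[4.5]dec-8-en-7-one | O=C1C=CCC2(C1)OCCO2 | intermediate
4 | 8-iodo-1,4-dioxaspiro[4.5]dec-8-en-7-one | O=C1C(I)=CCC2(C1)OCCO2 | intermediate
5 | (7R)-8-iodo-1,4-dioxaspiro[4.5]dec-8-en-7-ol | IC1=CCC2(OCCO2)C[C@H]1O | intermediate
6 | tert-butyl{[(7R)-8-iodo-1,4-dioxaspiro[4.5]dec-8-en-7-yl]oxy}dimethylsilane | IC1=CCC2(OCCO2)C[C@H]1O[Si](C)(C)C(C)(C)C | intermediate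
7 | (2E,6E)-farnesyl bromide | BrC/C=C(\C)CC/C=C(\C)CCC=C(C)C | starting material
8 | [(7R)-7-(TBS-oxy)-1,4-dioxaspiro[4.5]dec-8-en-8-yl]lithium | [Li]C1=CCC2(OCCO2)C[C@H]1O[Si](C)(C)C(C)(C)C | intermediate (not isolated)
9 | [(7R)-7-(TBS-oxy)-1,4-dioxaspiro[4.5]dec-8-en-8-yl]zinc chloride | Cl[Zn]C1=CCC2(OCCO2)C[C@H]1O[Si](C)(C)C(C)(C)C | intermediate (not isolated)
10 | tert-butyl{[(7R)-8-farnesyl-1,4-dioxaspiro[4.5]dec-8-en-7-yl]oxy}dimethylsilane | CC(C)=CCC/C(C)=C/CC/C(C)=C/CC1=CCC2(OCCO2)C[C@H]1O[Si](C)(C)C(C)(C)C | intermediate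
11 | (5R)-5-(TBS-oxy)-4-farnesylcyclohex-3-en-1-one | CC(C)=CCC/C(C)=C/CC/C(C)=C/CC1=CCC(=O)C[C@H]1O[Si](C)(C)C(C)(C)C | intermediate
12 | potassium (5R)-5-(TBS-oxy)-4-farnesylcyclohexa-1,3-dien-1-olate | CC(C)=CCC/C(C)=C/CC/C(C)=C/CC1=CC=C([O-])C[C@H]1O[Si](C)(C)C(C)(C)C.[K+] | intermediate (not isolated)
13 | (5R)-5-(TBS-oxy)-4-farnesylcyclohexa-1,3-dien-1-yl trifluoromethanesulfonate | CC(C)=CCC/C(C)=C/CC/C(C)=C/CC1=CC=C(OS(=O)(=O)C(F)(F)F)C[C@H]1O[Si](C)(C)C(C)(C)C | intermediate
14 | [(5R)-5-(TBS-oxy)-4-farnesylcyclohexa-1,3-dien-1-yl]methanol | CC(C)=CCC/C(C)=C/CC/C(C)=C/CC1=CC=C(CO)C[C@H]1O[Si](C)(C)C(C)(C)C | intermediate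
15 | (R)-mevalonolactone | C[C@@]1(O)CCOC(=O)C1 | starting material
16 | potassium (3R)-3,5-dihydroxy-3-methylpentanoate | [O-]C(=O)C[C@](C)(O)CCO.[K+] | intermediate (not isolated)
17 | prop-2-en-1-yl (3R)-3,5-dihydroxy-3-methylpentanoate | C=CCOC(=O)C[C@](C)(O)CCO | intermediate
18 | prop-2-en-1-yl (3R)-3-hydroxy-3-methyl-5-oxopentanoate | C=CCOC(=O)C[C@](C)(O)CC=O | intermediate (not isolated)
19 | (3R)-3-hydroxy-3-methyl-5-oxo-5-(prop-2-en-1-yloxy)pentanoic acid | C=CCOC(=O)C[C@](C)(O)CC(=O)O | intermediate
20 | [(5R)-5-(TBS-oxy)-4-farnesylcyclohexa-1,3-dien-1-yl]methyl prop-2-en-1-yl (3S)-3-hydroxy-3-methylpentanedioate (key-step substrate) | CC(C)=CCC/C(C)=C/CC/C(C)=C/CC1=CC=C(COC(=O)C[C@@](C)(O)CC(=O)OCC=C)C[C@H]1O[Si](C)(C)C(C)(C)C | intermediate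
21 | endoperoxide: [(1R,4R,7R)-7-(TBS-oxy)-1-farnesyl-2,3-dioxabicyclo[2.2.2]oct-5-en-4-yl]methyl prop-2-en-1-yl (3S)-3-hydroxy-3-methylpentanedioate, O–O bridge anti to the silyloxy group (key-step product) | CC(C)=CCC/C(C)=C/CC/C(C)=C/C[C@@]12OO[C@@](COC(=O)C[C@@](C)(O)CC(=O)OCC=C)(C=C1)C[C@H]2O[Si](C)(C)C(C)(C)C | intermediate
22 | syn-bis-epoxide: C2–C3 and C4–C5 oxiranes cis to each other and trans to the C1 TBS-oxy group; C7 allyl (3S)-hydroxymethylglutarate | CC(C)=CCC/C(C)=C/CC/C(C)=C/C[C@@]12O[C@@H]1[C@@H]3O[C@]3(COC(=O)C[C@@](C)(O)CC(=O)OCC=C)C[C@H]2O[Si](C)(C)C(C)(C)C | intermediate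
23 | 22 with the allyl ester cleaved to the free carboxylic acid | CC(C)=CCC/C(C)=C/CC/C(C)=C/C[C@@]12O[C@@H]1[C@@H]3O[C@]3(COC(=O)C[C@@](C)(O)CC(=O)O)C[C@H]2O[Si](C)(C)C(C)(C)C | intermediate (not isolated)
24 | 23 with the C1 hydroxyl free (C1–OH trans to both oxiranes) | CC(C)=CCC/C(C)=C/CC/C(C)=C/C[C@@]12O[C@@H]1[C@@H]3O[C@]3(COC(=O)C[C@@](C)(O)CC(=O)O)C[C@H]2O | intermediate
25 | C1 ketone of 24 (syn-bis-epoxy cyclohexanone) | CC(C)=CCC/C(C)=C/CC/C(C)=C/C[C@@]12O[C@@H]1[C@@H]3O[C@]3(COC(=O)C[C@@](C)(O)CC(=O)O)CC2=O | intermediate (not isolated)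
26 | CNP0134663.2: (3S)-3-hydroxy-5-{[(1R,5R,6R)-5-hydroxy-2-oxo-1-farnesyl-7-oxabicyclo[4.1.0]hept-3-en-4-yl]methoxy}-3-methyl-5-oxopentanoic acid | CC(C)=CCC/C(C)=C/CC/C(C)=C/C[C@@]12O[C@@H]1[C@H](O)C(COC(=O)C[C@@](C)(O)CC(=O)O)=CC2=O | target

**Totals.** 15 steps in all; longest linear sequence 13 steps (steps 1–8, then 11–15); the side-chain acid takes 2 steps (9–10).

**Steps most likely to fail**

Step 12. Ene-type hydroperoxidation of the chain double bonds may compete with the cycloaddition, and some oxygen may add on the silyloxy face. Fallback: the order of acylation and oxygenation is reversed, so that the more electron-rich, unacylated diene is oxidised and none of the side-chain acid is at stake. Setting out from 14, photooxygenation under the same conditions should give the hydroxymethyl endoperoxide F1. Co(TPP) should then rearrange it to the hydroxymethyl syn-bis-epoxide F2, whose single free hydroxyl is esterified with 19 (iPrN=C=NiPr, 4-(dimethylamino)pyridine), rejoining the route at 22.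

Step 7. The extended dienolate may expel the C1 silyloxide (vinylogous β-elimination) and aromatise, or deprotonation may occur at C6. Fallback: no strong base and no standing enolate. Setting out from 11, soft enolisation with Me3SiOTf and Et3N in CH2Cl2 at −78 °C should give the trimethylsilyl dienol ether F3. CsF with N-phenylbis(trifluoromethanesulfonimide) in 1,2-dimethoxyethane then releases the enolate only in the presence of the triflating agent, rejoining the route at 13.

Step 8. At 90 °C the silyloxy diene may lose silanol and aromatise, and hydroxymethyl transfer from tin may be slow. Fallback: C7 is brought in as carbon monoxide at room temperature. Setting out from 13, methoxycarbonylation (Pd(OAc)2, PPh3, CO at 1 atm, MeOH, Et3N, DMF, rt) should give the methyl dienoate F4, which iBu2AlH in CH2Cl2 at −78 °C reduces to 14.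

**Further compounds**

F1 | step 12 | [(1R,4R,7R)-7-(TBS-oxy)-1-farnesyl-2,3-dioxabicyclo[2.2.2]oct-5-en-4-yl]methanol | CC(C)=CCC/C(C)=C/CC/C(C)=C/C[C@@]12OO[C@@](CO)(C=C1)C[C@H]2O[Si](C)(C)C(C)(C)C
F2 | step 12 | hydroxymethyl syn-bis-epoxide (C2–C3 and C4–C5 oxiranes trans to the C1 TBS-oxy group, free C7 hydroxyl) | CC(C)=CCC/C(C)=C/CC/C(C)=C/C[C@@]12O[C@@H]1[C@@H]3O[C@]3(CO)C[C@H]2O[Si](C)(C)C(C)(C)C
F3 | step 7 | tert-butyldimethyl{[(1R)-2-farnesyl-5-(trimethylsilyloxy)cyclohexa-2,4-dien-1-yl]oxy}silane | CC(C)=CCC/C(C)=C/CC/C(C)=C/CC1=CC=C(O[Si](C)(C)C)C[C@H]1O[Si](C)(C)C(C)(C)C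
F4 | step 8 | methyl (5R)-5-(TBS-oxy)-4-farnesylcyclohexa-1,3-diene-1-carboxylate | CC(C)=CCC/C(C)=C/CC/C(C)=C/CC1=CC=C(C(=O)OC)C[C@H]1O[Si](C)(C)C(C)(C)C
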